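**Assumption:** the SMILES is read as epimesquitol-(4β→6)-epimesquitol-4β-ol, (2R,3R,4S) in both flavan units, with the interflavan bond running from C4 of the upper unit to C6 of the lower unit (the carbon ortho to its 7-OH). The antipode of the carbene ligand in step 5 that leads to the (2R,3R) series has to be fixed in a first small-scale run.

## Analysis of the target

The target is a B-type biflavanoid. An upper 3′,4′,7,8-tetrahydroxyflavan-3-ol unit (benzo ring A, catechol ring B, pyran ring C) is bonded through C4 of ring C to C6 of benzo ring D of a lower 3′,4′,7,8-tetrahydroxyflavan-3,4-diol unit (catechol ring E, pyran ring F). There are six stereocentres, (2R,3R,4S) in each unit. In ring C and in ring F alike, H-2 and H-3 are cis, and the C4 substituent (the ring-D aryl group in ring C, the hydroxyl in ring F) is trans to the 3-OH.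

The feature the route is built on: rings C and F are stereochemically the same ring. Each is what melacacidin (11's monomer, the (2R,3R,4R)-flavan-3,4-diol with H-2, H-3 and H-4 all on one face of its pyran ring) gives when its C4–O bond is replaced with inversion. The target is two melacacidins minus one water. The all-cis hydrogen face of melacacidin is the signature of a syn delivery of hydrogen to C2=C3 and C4=O of a flat flavonol.

Sensitive groups are the eight phenolic hydroxyls in four catechol pairs (air oxidation, worst in base) and the benzylic C4–OH of ring F. That hydroxyl is para to the 7-OH of ring D, ionises in dilute acid to a quinone methide, and can be lost by hydrogenolysis.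

The hard points are three. The 2,3-cis relation is needed twice, and the usual asymmetric entries to flavans deliver 2,3-trans. The 7,8-dihydroxy nucleus is a weak carbon nucleophile with two free positions (C6 and C5) and competing oxygen nucleophiles. The product carries the same ionisable C4–OH as its monomer, so it can react on, and no forcing deprotection is tolerable at the end.

## Retrosynthetic reasoning

**11 to two molecules of 8.** The only bond between the halves, C4 (ring C)–C6 (ring D), is cut, and the C4–OH of ring F is recognised as an epimerised melacacidin hydroxyl. Both fragments are then the same compound, melacacidin 8. In the forward direction 8 ionises in dilute acid to the para-quinone methide 9. Solvent return on the face anti to the 3-OH gives the 4β-ol 10, and C6 of 10 adds to 9 on the same face. This is a dehydrative homodimerisation: one monomer instead of two differently protected ones, and no protecting group on the final product.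

**8 to 7.** The five hydroxyls that must survive base, peroxide and hydrogenation are masked as benzyl ethers, removed in one hydrogenolysis. The forward reaction has to spare the benzylic C4–OH.

**7 to 6 (key disconnection).** The three C–H bonds at C2, C3 and C4, all on one face of ring C, are removed. What remains is the flat, achiral flavonol ether 6. The forward reaction is a hydrogenation that must deliver two equivalents of hydrogen to a single enantioface of the pyranone ring. This one operation creates C2 and C3 of both units of 11 directly. The two C4 centres of 11 follow from C3 by relay in the last step, so all six stereocentres descend from it. The cut is made here and not at a ring bond because 2,3-cis is exactly what a syn addition gives and what ring-closing routes do not.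

**6 to 5 to 4.** The 3-O-benzyl group comes from O-alkylation of flavonol 5. The pyranone ring of 5 (O1–C2 bond and C3–O bond) comes from chalcone 4 by oxidative cyclisation.

**4 to 2 and 3; 2 to 1.** The enone double bond is cut by a crossed aldol condensation into acetophenone 2 and aldehyde 3. Compound 2 is the selective dibenzyl ether of gallacetophenone 1. Both 1 and 3 are catalogue compounds.

## Alternatives that were turned down

**Alternative 1:** the textbook route. Disconnection: the interflavan C4–C6 bond between two different, fully protected flavan units. Forward key step: Lewis-acid (TMSOTf) coupling of the C4-activated electrophile A2 with an excess of the C4-hydroxy nucleophile A3, then global hydrogenolysis. Both partners derive from tetra-O-benzylepimesquitol A1, reached by asymmetric dihydroxylation, cyclisation and an oxidation–reduction at C3. Turned down because: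
- the stereocentres are built one at a time, and the cis relation needs a detour through the C3 ketone, about nine steps to A1;
- the same monomer must be taken through two C4 functionalisations and two protecting-group patterns, and the C4–OH of A3 must be shielded from the Lewis acid;
- a benzylated 7,8-dioxygenated ring has lost the free 7-OH that makes C6 nucleophilic, so the coupling is asked of the least reactive form;
- it ends with hydrogenolysis of eight benzyl ethers next to a benzylic alcohol, on the most valuable compound of the route, after more than fifteen steps.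

**Alternative 2:** Disconnection: the O1–C2 bond of each pyran ring, with the stereocentres taken from an epoxide. Forward key step: asymmetric Julià–Colonna epoxidation–cyclisation of chalcone 4 to the dihydroflavonol A4, then hydride reduction of the ketone. Turned down on mechanism: ring closure by the phenol with inversion at the benzylic carbon can only give the 2,3-trans compound, and A4 leads to the mesquitol (2,3-trans) series. Correcting C3 means a substitution with inversion at an α-ketol next to an aryl-bearing C2–H, where elimination to the aromatic flavonol 5 and enolisation compete. The method that sets the stereocentres sets the wrong relative configuration for this target.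

**Alternative 3:** Disconnection: ring C by a [4+2] cycloaddition (O1–C2 and C3–C4 bonds), with the lower unit already on the future C4. Forward key step: hetero-Diels–Alder reaction of the ortho-quinone methide generated from benzhydrol A5 with the (Z)-enol acetate A6, which would set C2, C3 and C4 together. Turned down because:
- the oxygen-bearing alkene carbon of A6 must bond to C4, so the aryl group must outweigh the enol oxygen in directing, and the opposite regiochemistry (an isoflavan-type acetal) is at least as likely;
- the endo preference puts the 2-aryl and 4-aryl groups cis, while the target has them trans;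
- facial control would have to come from the remote stereocentres of ring F;
- A5 needs the complete lower unit first, so no step is saved.

Key step: step 5

## Route

Step 1
Reactants: 1 1-(2,3,4-trihydroxyphenyl)ethanone (gallacetophenone)
Product: 2 1-[3,4-bis(benzyloxy)-2-hydroxyphenyl]ethanone
Conditions: BnBr (2.1 equiv), K2CO3 (2.1 equiv), DMF, 20 to 40 °C
Reagents that add atoms: benzyl bromide, BrCc1ccccc1
Why: Williamson ether synthesis; the 2-OH is tied up in a hydrogen bond to the acetyl C=O and is the least acidic and least nucleophilic hydroxyl, so two equivalents of base and bromide should stop at the 3,4-dibenzyl ether.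

Step 2
Reactants: 2 1-[3,4-bis(benzyloxy)-2-hydroxyphenyl]ethanone; 3 3,4-bis(benzyloxy)benzaldehyde
Product: 4 (E)-1-[3,4-bis(benzyloxy)-2-hydroxyphenyl]-3-[3,4-bis(benzyloxy)phenyl]prop-2-en-1-one
Conditions: KOH (aq, 5 equiv), EtOH/THF, 20 °C; then aq HCl
Reagents that add atoms: none
Why: Claisen–Schmidt (crossed aldol) condensation; 3 has no enolisable hydrogen and dehydration of the aldol is driven by conjugation, which gives the E enone; benzyl ethers are inert to aqueous KOH.

Step 3
Reactants: 4 (E)-1-[3,4-bis(benzyloxy)-2-hydroxyphenyl]-3-[3,4-bis(benzyloxy)phenyl]prop-2-en-1-one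
Product: 5 7,8-bis(benzyloxy)-2-[3,4-bis(benzyloxy)phenyl]-3-hydroxy-4H-chromen-4-one (tetra-O-benzylmelanoxetin)
Conditions: H2O2 (30% aq), NaOH (aq), MeOH/THF, 0 to 20 °C; then aq HCl
Reagents that add atoms: hydrogen peroxide, OO
Why: Algar–Flynn–Oyamada reaction: alkaline peroxide oxidises the enone, the 2′-phenolate closes ring C (O1–C2 bond) and the dihydroflavonol is oxidised on to the flavonol; with no substituent at C6′ of the chalcone the flavonol and not the aurone is the expected product.

Step 4
Reactants: 5 7,8-bis(benzyloxy)-2-[3,4-bis(benzyloxy)phenyl]-3-hydroxy-4H-chromen-4-one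
Product: 6 3,7,8-tris(benzyloxy)-2-[3,4-bis(benzyloxy)phenyl]-4H-chromen-4-one (penta-O-benzylmelanoxetin)
Conditions: BnBr (1.3 equiv), K2CO3 (1.5 equiv), DMF, 50 °C
Reagents that add atoms: benzyl bromide, BrCc1ccccc1
Why: Williamson ether synthesis on the acidic enolic 3-OH; it removes the only acidic, metal-chelating group before the hydrogenation and leaves a single type of protecting group for one deprotection.

Step 5
Reactants: 6 3,7,8-tris(benzyloxy)-2-[3,4-bis(benzyloxy)phenyl]-4H-chromen-4-one
Product: 7 (2R,3R,4R)-3,7,8-tris(benzyloxy)-2-[3,4-bis(benzyloxy)phenyl]-3,4-dihydro-2H-chromen-4-ol (penta-O-benzylmelacacidin)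
Conditions: H2 (100 bar), [Ru(cod)(2-methylallyl)2] (5 mol%), (R,R)-1,3-bis[1-(1-naphthyl)ethyl]imidazolinium tetrafluoroborate (SINpEt·HBF4, 10 mol%), KOt-Bu (12 mol%), toluene, 40 °C
Reagents that add atoms: none
Why: Proposed new method: the chiral bis(N-heterocyclic carbene) complex of divalent ruthenium formed from the three catalyst components is expected to coordinate one face of the flat pyranone ring of 6 and to add hydrogen syn across the tetrasubstituted enol-ether bond C2=C3, after which the C4 ketone of the resulting 2,3-cis-3-benzyloxyflavanone is reduced from the same, less hindered face (anti to the C2 aryl and C3 benzyloxy groups), so that H-2, H-3 and H-4 end up on one face. The closest known reaction types are the enantioselective hydrogenation of flavones and chromones to cis-flavan-4-ols with this catalyst family and the heterogeneous hydrogenation of flavonol ethers to racemic 2,3-cis-3,4-cis-flavan-3,4-diols; enantioface-selective hydrogenation of a flavone that carries an oxygen at C3 has not been shown and is what is proposed. No ring is closed. C2 and C3 are controlled by the catalyst (choice of enantioface, with the ligand antipode picked to give 2R,3R) and their cis relation by the syn mechanism of addition; C4 is controlled by substrate and catalyst acting in the same sense, and an error at C4 is harmless because step 7 ionises that centre. The step needs chemoselectivity for the pyranone over six benzene rings and five benzyl C–O bonds, which a homogeneous ruthenium catalyst at 40 °C without palladium or acid should respect, and it needs the intermediate ketone not to ring-open by retro-oxa-Michael reaction, which the small, carbene-bound amount of base should ensure.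

Step 6
Reactants: 7 (2R,3R,4R)-3,7,8-tris(benzyloxy)-2-[3,4-bis(benzyloxy)phenyl]-3,4-dihydro-2H-chromen-4-ol
Product: 8 melacacidin [(2R,3R,4R)-2-(3,4-dihydroxyphenyl)-3,4-dihydro-2H-chromene-3,4,7,8-tetrol]
Conditions: H2 (1 atm), Pd(OH)2/C, THF/EtOAc/H2O, 20 °C, acid-free, stopped after uptake of five equivalents
Reagents that add atoms: none
Why: Hydrogenolysis of benzyl ethers; the four aryl benzyl ethers and the alkyl benzyl ether at O3 cleave under neutral conditions under which a secondary benzylic alcohol is normally retained, and no stereocentre is touched; acid is excluded so that C4 does not ionise.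

Step 7
Reactants: 8 melacacidin (two molecules)
Product: 11 epimesquitol-(4β→6)-epimesquitol-4β-ol (target), via para-quinone methide 9 (not isolated), via isomelacacidin 10 (not isolated)
Conditions: 0.1 M aq HCl (degassed), 0.2 M in 8, argon, 25 to 40 °C, stopped at partial conversion; Sephadex LH-20 (EtOH), recovered monomer recycled
Reagents that add atoms: water, O
Why: Acid-catalysed condensation of a flavan-3,4-diol with a phenolic nucleus (biogenetic-type Friedel–Crafts alkylation through a quinone methide): the C4–OH, para to the 7-OH, ionises to 9, water returns on the face anti to the axial 3-OH to give the 3,4-trans diol 10, and C6 of 10 (ortho to the 7-OH and para to O1, the most electron-rich free carbon) adds to 9 on the same face, which sets C4 of ring C as 4β (S) and leaves C4 of ring F as the 4β-ol (S). Ether-linked products re-ionise under these conditions while the C–C bond to a 7,8-dihydroxy ring should not, so material should drain towards 11, and partial conversion limits trimers.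

## Compound list

1 | 1-(2,3,4-trihydroxyphenyl)ethanone (gallacetophenone) | CC(=O)c1ccc(O)c(O)c1O | starting material
2 | 1-[3,4-bis(benzyloxy)-2-hydroxyphenyl]ethanone | CC(=O)c1ccc(OCc2ccccc2)c(OCc2ccccc2)c1O | intermediate
3 | 3,4-bis(benzyloxy)benzaldehyde | O=Cc1ccc(OCc2ccccc2)c(OCc2ccccc2)c1 | starting material
4 | (E)-1-[3,4-bis(benzyloxy)-2-hydroxyphenyl]-3-[3,4-bis(benzyloxy)phenyl]prop-2-en-1-one | O=C(/C=C/c1ccc(OCc2ccccc2)c(OCc2ccccc2)c1)c1ccc(OCc2ccccc2)c(OCc2ccccc2)c1O | intermediate
5 | 7,8-bis(benzyloxy)-2-[3,4-bis(benzyloxy)phenyl]-3-hydroxy-4H-chromen-4-one | O=c1c(O)c(-c2ccc(OCc3ccccc3)c(OCc3ccccc3)c2)oc2c(OCc3ccccc3)c(OCc3ccccc3)ccc12 | intermediate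
6 | 3,7,8-tris(benzyloxy)-2-[3,4-bis(benzyloxy)phenyl]-4H-chromen-4-one | O=c1c(OCc2ccccc2)c(-c2ccc(OCc3ccccc3)c(OCc3ccccc3)c2)oc2c(OCc3ccccc3)c(OCc3ccccc3)ccc12 | intermediate
7 | (2R,3R,4R)-3,7,8-tris(benzyloxy)-2-[3,4-bis(benzyloxy)phenyl]-3,4-dihydro-2H-chromen-4-ol | c1ccccc1COc1ccc2c(c1OCc1ccccc1)O[C@H](c1ccc(OCc3ccccc3)c(OCc3ccccc3)c1)[C@H](OCc1ccccc1)[C@@H]2O | intermediate
8 | melacacidin, (2R,3R,4R)-2-(3,4-dihydroxyphenyl)-3,4-dihydro-2H-chromene-3,4,7,8-tetrol | Oc1ccc2c(c1O)O[C@H](c1ccc(O)c(O)c1)[C@H](O)[C@@H]2O | intermediate
9 | para-quinone methide, (2R,3R)-2-(3,4-dihydroxyphenyl)-3,8-dihydroxy-2,3-dihydro-7H-chromen-7-one | O=C1C=CC2=C[C@@H](O)[C@@H](c3ccc(O)c(O)c3)OC2=C1O | intermediate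
10 | isomelacacidin, (2R,3R,4S)-2-(3,4-dihydroxyphenyl)-3,4-dihydro-2H-chromene-3,4,7,8-tetrol | Oc1ccc2c(c1O)O[C@H](c1ccc(O)c(O)c1)[C@H](O)[C@H]2O | intermediate
11 | (2R,3R,4S)-2-(3,4-dihydroxyphenyl)-6-[(2R,3R,4S)-2-(3,4-dihydroxyphenyl)-3,7,8-trihydroxy-3,4-dihydro-2H-chromen-4-yl]-3,4-dihydro-2H-chromene-3,4,7,8-tetrol | Oc1ccc([C@H]2Oc3c(ccc(O)c3O)[C@H](c3cc4c(c(O)c3O)O[C@H](c3ccc(O)c(O)c3)[C@H](O)[C@H]4O)[C@H]2O)cc1O | target

## Step count and risks

Total step count: 7. Longest linear sequence: 7 steps (1 to 11); aldehyde 3 enters in step 2 as bought.

**Step 5 (key step, the one step proposed beyond known chemistry).** Most likely failures: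
- sluggish or incomplete hydrogenation of the tetrasubstituted, doubly oxygenated C2=C3 bond;
- weak discrimination between the two faces of the pyranone by the catalyst (low enantiomeric purity);
- arrest at the ketone stage;
- base-induced ring opening of the intermediate ketone with loss of the cis relation;
- slow saturation of benzene rings at high pressure.

An arrest at the ketone would be completed with hydride. Fallback with known chemistry, from 5 back to 8: 5 is debenzylated (H2, Pd/C, THF/MeOH) to melanoxetin F1. Heterogeneous hydrogenation of F1 over Raney nickel (H2, EtOH), the classical all-cis reduction of flavonols, gives racemic melacacidin, that is 8 together with its mirror image ent-melacacidin F2. The racemate is resolved by preparative chromatography on a cellulose carbamate chiral phase, and 8 enters step 7. Steps 4 to 6 are bypassed at the cost of half the material.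

**Step 7.** Most likely failures:
- further condensation of 11 through its own ionisable C4–OH (trimers and higher);
- attack through C5 of ring D or through oxygen, giving regioisomeric and ether-linked dimers;
- incomplete equilibration of the ring-F hydroxyl, leaving some 4α-ol epimer;
- slow reaction because the 7,8-dihydroxy ring is a weak nucleophile.

Fallback, from 8 back to 11: one portion of 8 is treated with phenylmethanethiol in acetic acid to give the 4β-benzylsulfanyl derivative F3 (thiolytic capture of 9, trans to the 3-OH). A second portion of 8 is epimerised in dilute acid and isolated as 10. F3 is then activated with AgBF4 in THF at 0 °C in the presence of a threefold excess of 10. Only the thioether ionises under these non-protic conditions, and the excess nucleophile suppresses oligomers. This yields 11, and unreacted 10 is recovered.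

**Step 6.** Most likely failures: hydrogenolysis of the benzylic C4–O bond once the 7-OH is free, and air oxidation of the catechols during work-up. Fallback, from 7 back to 8: Dess–Martin oxidation of 7 gives the 2,3-cis ketone F4, whose C4 oxygen cannot be lost by hydrogenolysis. Debenzylation (H2, Pd(OH)2/C) gives the free 2,3-cis-dihydroflavonol F5. Reduction with NaBH4 in EtOH at 0 °C returns 8. Any C4 epimer formed is 10 and serves equally in step 7.

**Step 1.** Most likely failure: over-alkylation at the chelated 2-OH or incomplete alkylation at the flanked 3-OH, giving mixtures. Fallback, from 1 back to 2: exhaustive benzylation (excess BnBr, K2CO3, DMF, 60 °C) gives the tribenzyl ether F6. The benzyl group ortho to the acetyl group is then removed selectively through the magnesium chelate (MgBr2·OEt2, toluene/Et2O, reflux; aq HCl work-up) to give 2.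

## Further compounds

F1 | step 5 | melanoxetin, 2-(3,4-dihydroxyphenyl)-3,7,8-trihydroxy-4H-chromen-4-one | O=c1c(O)c(-c2ccc(O)c(O)c2)oc2c(O)c(O)ccc12
F2 | step 5 | ent-melacacidin, (2S,3S,4S)-2-(3,4-dihydroxyphenyl)-3,4-dihydro-2H-chromene-3,4,7,8-tetrol | Oc1ccc2c(c1O)O[C@@H](c1ccc(O)c(O)c1)[C@@H](O)[C@H]2O
F3 | step 7 | (2R,3S,4S)-4-(benzylsulfanyl)-2-(3,4-dihydroxyphenyl)-3,4-dihydro-2H-chromene-3,7,8-triol | Oc1ccc2c(c1O)O[C@H](c1ccc(O)c(O)c1)[C@H](O)[C@H]2SCc1ccccc1
F4 | step 6 | (2R,3S)-3,7,8-tris(benzyloxy)-2-[3,4-bis(benzyloxy)phenyl]-2,3-dihydro-4H-chromen-4-one | O=C1c2ccc(OCc3ccccc3)c(OCc3ccccc3)c2O[C@H](c2ccc(OCc3ccccc3)c(OCc3ccccc3)c2)[C@@H]1OCc1ccccc1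
F5 | step 6 | (2R,3S)-2-(3,4-dihydroxyphenyl)-3,7,8-trihydroxy-2,3-dihydro-4H-chromen-4-one | O=C1c2ccc(O)c(O)c2O[C@H](c2ccc(O)c(O)c2)[C@@H]1O
F6 | step 1 | 1-[2,3,4-tris(benzyloxy)phenyl]ethanone | CC(=O)c1ccc(OCc2ccccc2)c(OCc2ccccc2)c1OCc1ccccc1
A1 | alternative 1 | tetra-O-benzylepimesquitol, (2R,3R)-7,8-bis(benzyloxy)-2-[3,4-bis(benzyloxy)phenyl]-3,4-dihydro-2H-chromen-3-ol | O[C@@H]1Cc2ccc(OCc3ccccc3)c(OCc3ccccc3)c2O[C@@H]1c1ccc(OCc2ccccc2)c(OCc2ccccc2)c1
A2 | alternative 1 | (2R,3R,4S)-7,8-bis(benzyloxy)-2-[3,4-bis(benzyloxy)phenyl]-4-(2-ethoxyethoxy)-3,4-dihydro-2H-chromen-3-ol | c1ccccc1COc1ccc2c(c1OCc1ccccc1)O[C@H](c1ccc(OCc3ccccc3)c(OCc3ccccc3)c1)[C@H](O)[C@H]2OCCOCC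
A3 | alternative 1 | (2R,3R,4S)-7,8-bis(benzyloxy)-2-[3,4-bis(benzyloxy)phenyl]-3,4-dihydro-2H-chromene-3,4-diol | c1ccccc1COc1ccc2c(c1OCc1ccccc1)O[C@H](c1ccc(OCc3ccccc3)c(OCc3ccccc3)c1)[C@H](O)[C@H]2O
A4 | alternative 2 | (2R,3R)-7,8-bis(benzyloxy)-2-[3,4-bis(benzyloxy)phenyl]-3-hydroxy-2,3-dihydro-4H-chromen-4-one | O=C1c2ccc(OCc3ccccc3)c(OCc3ccccc3)c2O[C@H](c2ccc(OCc3ccccc3)c(OCc3ccccc3)c2)[C@H]1O
A5 | alternative 3 | (2R,3R,4S)-2-(3,4-dihydroxyphenyl)-6-[hydroxy(2,3,4-trihydroxyphenyl)methyl]-3,4-dihydro-2H-chromene-3,4,7,8-tetrol | Oc1ccc(C(O)c2cc3c(c(O)c2O)O[C@H](c2ccc(O)c(O)c2)[C@H](O)[C@H]3O)c(O)c1O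
A6 | alternative 3 | (Z)-2-[3,4-bis(benzyloxy)phenyl]ethenyl acetate | CC(=O)O/C=C\c1ccc(OCc2ccccc2)c(OCc2ccccc2)c1
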